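**Retrosynthetic overview**

1. Target 27 ⇐ diol 26 ⇐ diene 24 ⇐ enone 22. The C2 oxygen is put back last by hydroboration of the C1=C2 alkene, and the C6 ketone of 22 is temporary and is removed reductively.
2. Enone 22 ⇐ acid chloride 20: the C6–C7 bond and ring B come from attack of the isopropenyl group on a C6 acylium ion, followed by base equilibration of C5 and C9.
3. Feature on which the plan rests: with a ketone on C6, C5 (between C4 and C10) is its α-carbon and C9 is its vinylogous γ-carbon across C7=C8 of ring B. Of the C5/C9/C10 triad only quaternary C10 then needs kinetic control, and C10 is the allylic partner, through C1, of the oxygen-bearing C2 of ring A.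
4. Acid chloride 20 ⇐ β-keto ester 15 ⇐ 6 + 7 + 14: C9–C10 by Carroll rearrangement (chirality transfer C2 → C10), C9–C11 by alkylation with the citronellol-derived iodide.
5. Ring A is made first (step 1, from mesityl oxide and allyl acetoacetate), ring B second (step 12).

Key step: step 12

Remark on the chemistry: labdane numbering is used for all intermediates; ring A is built as its allyl ester so that the shielded C6 carboxyl can be freed at the allyl carbon, the chain carries an acetate throughout, and compounds 5–21 are carried as epimer mixtures at C5 (from 15 on also at C9), which their SMILES leave open because both centres are set only in step 12.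

**Route**

Step 1
Reactants: 1 mesityl oxide; 2 allyl acetoacetate
Product: 5 allyl 2,6,6-trimethyl-4-oxocyclohex-2-ene-1-carboxylate (racemic), via Michael adduct 3 (not isolated), via cyclic aldol 4 (not isolated)
Conditions: BF3·OEt2 (1 equiv), neat, 0 °C → rt
Reagents that add atoms: none
Why: Lewis-acid-promoted Michael addition of the acetoacetate enol to mesityl oxide, then intramolecular aldol condensation of the former mesityl methyl ketone onto the acetyl carbonyl (Robinson-type annulation, established for the ethyl ester), should give ring A with the C4 gem-dimethyl group, the C10 methyl, the C2 ketone and the C6 ester carbon in place; C5 is racemic here and is corrected in step 12.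

Step 2
Reactants: 5 allyl 2,6,6-trimethyl-4-oxocyclohex-2-ene-1-carboxylate
Product: 6 allyl (4R)-4-hydroxy-2,6,6-trimethylcyclohex-2-ene-1-carboxylate (labdane C2 R; both C5 epimers)
Conditions: (S)-2-methyl-CBS-oxazaborolidine (15 mol %), catecholborane (1.5 equiv), toluene, −78 °C; aqueous work-up
Reagents that add atoms: none
Why: Corey–Bakshi–Shibata reduction in which the C1=C10 alkenyl arm takes the large-group position and the C3 methylene the small one, so the (S)-catalyst should deliver hydride to the face that gives the (R)-carbinol at C2 under reagent control in both antipodes of 5, while catecholborane at −78 °C leaves the allyl ester alkene untouched.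

Step 3
Reactants: 6 allyl (4R)-4-hydroxy-2,6,6-trimethylcyclohex-2-ene-1-carboxylate; 7 2,2,6-trimethyl-4H-1,3-dioxin-4-one
Product: 8 allyl (4R)-4-(3-oxobutanoyloxy)-2,6,6-trimethylcyclohex-2-ene-1-carboxylate
Conditions: xylene, 135 °C, acetone distilled off
Reagents that add atoms: none
Why: thermal cycloreversion of the dioxinone gives acetylketene, which acylates the secondary allylic alcohol under neutral conditions (acetoacetylation) without touching the C2 centre or ionising the allylic C–O bond.

Step 4
Reactants: 9 (S)-citronellol
Product: 10 (S)-citronellyl acetate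
Conditions: Ac2O, pyridine, DMAP (cat.), CH2Cl2, rt
Reagents that add atoms: acetic anhydride, CC(=O)OC(C)=O
Why: DMAP-catalysed acetylation of the primary alcohol installs at C15 the ester that the target itself carries; C13 is not involved.

Step 5
Reactants: 10 (S)-citronellyl acetate
Product: 12 (4S)-6-acetoxy-4-methylhexanoic acid, via aldehyde 11 (not isolated)
Conditions: RuCl3·xH2O (2 mol %), NaIO4 (4.1 equiv), CCl4/MeCN/H2O 2:2:3, rt
Reagents that add atoms: sodium periodate, [Na+].[O-]I(=O)(=O)=O; water, O
Why: RuO4-catalysed oxidative cleavage of the trisubstituted alkene releases acetone and the aldehyde, which is oxidised on to the acid in the same flask; the remote C13 centre is unaffected.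

Step 6
Reactants: 12 (4S)-6-acetoxy-4-methylhexanoic acid
Product: 14 (3R)-5-iodo-3-methylpentyl acetate, via acyl hypoiodite 13 (not isolated)
Conditions: PhI(OAc)2, I2, cyclohexane, hν (tungsten lamp), reflux
Reagents that add atoms: iodine, II
Why: Hunsdiecker-type iododecarboxylation under Suárez conditions, in which the acyl hypoiodite formed in the flask is photolysed, the acyloxy radical loses CO2 and the primary radical is trapped by iodine, removes the surplus carbon so that iodine sits on C11; the change of descriptor at C13 is only nominal.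

Step 7
Reactants: 8 allyl (4R)-4-(3-oxobutanoyloxy)-2,6,6-trimethylcyclohex-2-ene-1-carboxylate; 14 (3R)-5-iodo-3-methylpentyl acetate
Product: 15 allyl (4R)-4-{[(5S)-7-acetoxy-2-acetyl-5-methylheptanoyl]oxy}-2,6,6-trimethylcyclohex-2-ene-1-carboxylate (C9 epimers)
Conditions: NaH (1.0 equiv), THF/DMF 4:1, 0 °C; then 14, 50 °C
Reagents that add atoms: none
Why: acetoacetic ester alkylation, in which the sodium enolate of the β-keto ester is C-alkylated by the unhindered primary iodide (SN2) to form C9–C11; the new C9 centre is uncontrolled and of no consequence.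

Step 8
Reactants: 15 allyl (4R)-4-{[(5S)-7-acetoxy-2-acetyl-5-methylheptanoyl]oxy}-2,6,6-trimethylcyclohex-2-ene-1-carboxylate
Product: 17 allyl (2S)-2-[(6S)-8-acetoxy-6-methyl-2-oxooctan-3-yl]-2,6,6-trimethylcyclohex-3-ene-1-carboxylate (epimers at C5 and C9), via beta-keto acid 16 (not isolated)
Conditions: decalin (degassed), 180 °C, Ar
Reagents that add atoms: none
Why: Carroll rearrangement, a [3,3]-sigmatropic shift of the ester enol across the C2–C1=C10 allyl unit, should form C9–C10 suprafacially on the face that carried the C2 oxygen, so the (R)-C2 centre is traded for the quaternary C10 centre of the target series (C20 anti to the former C–O bond), and the β-keto acid loses CO2 at the reaction temperature to leave the C8 methyl ketone.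

Step 9
Reactants: 17 allyl (2S)-2-[(6S)-8-acetoxy-6-methyl-2-oxooctan-3-yl]-2,6,6-trimethylcyclohex-3-ene-1-carboxylate
Product: 18 allyl (2S)-2-[(6S)-8-acetoxy-2,6-dimethyloct-1-en-3-yl]-2,6,6-trimethylcyclohex-3-ene-1-carboxylate (epimers at C5 and C9)
Conditions: Zn, CH2Br2, TiCl4, THF/CH2Cl2, 0 °C → rt
Reagents that add atoms: dibromomethane, BrCBr
Why: Takai–Lombardo methylenation, whose non-basic zinc/titanium methylene reagent converts the hindered, enolisable C8 methyl ketone into the isopropenyl group (the new carbon is C7) and leaves the three ester groups alone.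

Step 10
Reactants: 18 allyl (2S)-2-[(6S)-8-acetoxy-2,6-dimethyloct-1-en-3-yl]-2,6,6-trimethylcyclohex-3-ene-1-carboxylate
Product: 19 (2S)-2-[(6S)-8-acetoxy-2,6-dimethyloct-1-en-3-yl]-2,6,6-trimethylcyclohex-3-ene-1-carboxylic acid (epimers at C5 and C9)
Conditions: Pd(PPh3)4 (5 mol %), morpholine (5 equiv), THF, rt; aq. citric acid
Reagents that add atoms: none
Why: Tsuji–Trost deallylation, in which zerovalent palladium ionises the allyl–oxygen bond and morpholine traps the allyl fragment, frees the acid flanked by C4 and C10 without any attack at its shielded carbonyl and under conditions too mild to lactonise it onto the isopropenyl group.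

Step 11
Reactants: 19 (2S)-2-[(6S)-8-acetoxy-2,6-dimethyloct-1-en-3-yl]-2,6,6-trimethylcyclohex-3-ene-1-carboxylic acid
Product: 20 (2S)-2-[(6S)-8-acetoxy-2,6-dimethyloct-1-en-3-yl]-2,6,6-trimethylcyclohex-3-ene-1-carbonyl chloride (epimers at C5 and C9)
Conditions: 1-chloro-N,N,2-trimethylprop-1-en-1-amine (1.3 equiv), CH2Cl2, 0 °C → rt; volatiles removed, used crude
Reagents that add atoms: 1-chloro-N,N,2-trimethylprop-1-en-1-amine (Ghosez reagent), CC(C)=C(Cl)N(C)C
Why: acid chloride formation with the Ghosez α-chloroenamine runs through an acyloxy-iminium chloride and releases only a neutral amide, so no HCl is present to add to the isopropenyl group or to close the δ-lactone.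

Step 12
Reactants: 20 (2S)-2-[(6S)-8-acetoxy-2,6-dimethyloct-1-en-3-yl]-2,6,6-trimethylcyclohex-3-ene-1-carbonyl chloride
Product: 22 (5R,9R,10S,13S)-15-acetoxylabda-1,7-dien-6-one, via beta-chloro ketone 21 (not isolated)
Conditions: SnCl4 (2.2 equiv), CH2Cl2, −78 → −20 °C; aq. NaHCO3; then DBU (3 equiv), toluene, 80 °C
Reagents that add atoms: none
Why: SnCl4 ionises 20 to a linear acylium ion at C6, which is attacked by the methylene terminus (C7) of the isopropenyl group so that the charge lands on tertiary C8 inside the new ring and is quenched by chloride to give 21; DBU then removes HCl by E1cB across C7–C8 and brings any deconjugated alkene isomer into conjugation with C6. The closest known reaction type is the intramolecular Friedel–Crafts-type (Darzens–Nenitzescu) acylation of a 1,1-disubstituted alkene by an acid chloride to a cyclohexenone, followed by base epimerisation of the α- and γ-centres of the enone. Ring B (C5–C6–C7–C8–C9–C10) closes in the 6-endo-trig mode, and both the cis and the trans isomers of 20 can reach the acylium carbon because the C5 and C10 arms are vicinal on ring A. C5 is set by reversible enolisation towards C5–C6, which should settle in the trans-fused junction with H-5 anti to C20, and C9 by reversible formation of the C6–C7–C8–C9 dienolate, which takes its proton back axially on the face opposite C20 and so leaves C11 equatorial; both outcomes are imposed by the fixed quaternary C10. The step needs the isopropenyl group to win over the C1–C2 alkene, which is secured because attack by C1 or C2 would give a secondary cation in a cyclobutanone or a bridged 7-norbornanone, and it needs C-acylation to outrun loss of CO, which the secondary nature of C5 and the low temperature should secure.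

Step 13
Reactants: 22 (5R,9R,10S,13S)-15-acetoxylabda-1,7-dien-6-one
Product: 23 (5R,9R,10S,13S)-15-acetoxylabda-1,7-dien-6-ol (C6 epimers; hydroxyl syn to C20 expected to predominate)
Conditions: NaBH4, CeCl3·7H2O, MeOH, −20 → 0 °C
Reagents that add atoms: none
Why: Luche reduction gives 1,2-reduction of the enone, hydride entering C6 from the face opposite the axial C4 and C10 methyls; the C6 configuration is immaterial because the carbinol is removed in step 14.

Step 14
Reactants: 23 (5R,9R,10S,13S)-15-acetoxylabda-1,7-dien-6-ol
Product: 24 (5R,9R,10R,13S)-15-acetoxylabda-1,7-diene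
Conditions: Et3SiH (5 equiv), BF3·OEt2 (1.5 equiv), CH2Cl2, −78 → −30 °C
Reagents that add atoms: none
Why: ionic (silane) deoxygenation, in which BF3 ionises the crowded allylic alcohol to the C6–C7–C8 allyl cation and Et3SiH delivers hydride to the less substituted terminus C6, should restore the trisubstituted C7=C8 alkene; C5 and C9 are not part of the cation and keep their configuration, and the isolated C1=C2 alkene is not protonated under these conditions.

Step 15
Reactants: 24 (5R,9R,10R,13S)-15-acetoxylabda-1,7-diene
Product: 26 (2R,5R,9R,10R,13S)-labd-7-ene-2,15-diol, via C2 organoborane 25 (not isolated)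
Conditions: 9-BBN (2 equiv), THF, 65 °C; then EtOH, 3 M NaOH, 30% H2O2, 0 → 50 °C
Reagents that add atoms: hydrogen peroxide, OO (oxygen on C2); 9-BBN, B1C2CCCC1CCC2 (its boron is carried only in 25)
Why: hydroboration–oxidation, in which 9-BBN should select the disubstituted C1=C2 alkene over the more hindered trisubstituted C7=C8 alkene, place boron on C2 away from quaternary C10 and add syn from the face opposite the axial C10 and C4 methyls, so that oxidation with retention gives the equatorial (2R)-alcohol; the alkaline peroxide also saponifies the C15 acetate.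

Step 16
Reactants: 26 (2R,5R,9R,10R,13S)-labd-7-ene-2,15-diol
Product: 27 (2R,5R,9R,10R,13S)-labd-7-ene-2,15-diyl diacetate (CNP0220683.1)
Conditions: Ac2O (4 equiv), pyridine, DMAP (cat.), CH2Cl2, rt
Reagents that add atoms: acetic anhydride, CC(=O)OC(C)=O
Why: DMAP-catalysed acetylation of the primary C15 and the equatorial secondary C2 hydroxyl groups completes the target without touching any stereocentre.

**Compound list**

1 | mesityl oxide (4-methylpent-3-en-2-one) | CC(C)=CC(C)=O | starting material
2 | allyl acetoacetate (prop-2-enyl 3-oxobutanoate) | CC(=O)CC(=O)OCC=C | starting material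
3 | allyl 2-acetyl-3,3-dimethyl-5-oxohexanoate (Michael adduct, racemic) | CC(=O)CC(C)(C)C(C(C)=O)C(=O)OCC=C | intermediate (not isolated)
4 | allyl 2-hydroxy-2,6,6-trimethyl-4-oxocyclohexane-1-carboxylate (cyclic aldol, isomer mixture) | C=CCOC(=O)C1C(C)(O)CC(=O)CC1(C)C | intermediate (not isolated)
5 | allyl 2,6,6-trimethyl-4-oxocyclohex-2-ene-1-carboxylate (racemic at C5) | C=CCOC(=O)C1C(C)=CC(=O)CC1(C)C | intermediate
6 | allyl (4R)-4-hydroxy-2,6,6-trimethylcyclohex-2-ene-1-carboxylate (C2 R in labdane numbering; both C5 epimers) | C=CCOC(=O)C1C(C)=C[C@H](O)CC1(C)C | intermediate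
7 | 2,2,6-trimethyl-4H-1,3-dioxin-4-one | CC1=CC(=O)OC(C)(C)O1 | starting material
8 | allyl (4R)-4-(3-oxobutanoyloxy)-2,6,6-trimethylcyclohex-2-ene-1-carboxylate (both C5 epimers) | C=CCOC(=O)C1C(C)=C[C@H](OC(=O)CC(C)=O)CC1(C)C | intermediate
9 | (S)-citronellol | OCC[C@@H](C)CCC=C(C)C | starting material
10 | (S)-citronellyl acetate | CC(=O)OCC[C@@H](C)CCC=C(C)C | intermediate
11 | (3S)-3-methyl-6-oxohexyl acetate | CC(=O)OCC[C@@H](C)CCC=O | intermediate (not isolated)
12 | (4S)-6-acetoxy-4-methylhexanoic acid | CC(=O)OCC[C@@H](C)CCC(=O)O | intermediate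
13 | (4S)-6-acetoxy-4-methylhexanoyl hypoiodite | CC(=O)OCC[C@@H](C)CCC(=O)OI | intermediate (not isolated)
14 | (3R)-5-iodo-3-methylpentyl acetate (C11 iodide, C13 as in the target) | CC(=O)OCC[C@@H](C)CCI | intermediate
15 | allyl (4R)-4-{[(5S)-7-acetoxy-2-acetyl-5-methylheptanoyl]oxy}-2,6,6-trimethylcyclohex-2-ene-1-carboxylate (epimers at C5 and C9) | C=CCOC(=O)C1C(C)=C[C@H](OC(=O)C(C(C)=O)CC[C@H](C)CCOC(C)=O)CC1(C)C | intermediate
16 | (5S)-7-acetoxy-2-acetyl-2-[(1-allyloxycarbonyl)-2,6,6-trimethylcyclohex-3-en-2-yl]-5-methylheptanoic acid (C10 as in 17; epimers at C5 and C9) | C=CCOC(=O)C1C(C)(C)CC=C[C@@]1(C)C(CC[C@H](C)CCOC(C)=O)(C(C)=O)C(=O)O | intermediate (not isolated)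
17 | allyl (2S)-2-[(6S)-8-acetoxy-6-methyl-2-oxooctan-3-yl]-2,6,6-trimethylcyclohex-3-ene-1-carboxylate (epimers at C5 and C9) | C=CCOC(=O)C1C(C)(C)CC=C[C@@]1(C)C(CC[C@H](C)CCOC(C)=O)C(C)=O | intermediate
18 | allyl (2S)-2-[(6S)-8-acetoxy-2,6-dimethyloct-1-en-3-yl]-2,6,6-trimethylcyclohex-3-ene-1-carboxylate (epimers at C5 and C9) | C=CCOC(=O)C1C(C)(C)CC=C[C@@]1(C)C(CC[C@H](C)CCOC(C)=O)C(C)=C | intermediate
19 | (2S)-2-[(6S)-8-acetoxy-2,6-dimethyloct-1-en-3-yl]-2,6,6-trimethylcyclohex-3-ene-1-carboxylic acid (epimers at C5 and C9) | OC(=O)C1C(C)(C)CC=C[C@@]1(C)C(CC[C@H](C)CCOC(C)=O)C(C)=C | intermediate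
20 | (2S)-2-[(6S)-8-acetoxy-2,6-dimethyloct-1-en-3-yl]-2,6,6-trimethylcyclohex-3-ene-1-carbonyl chloride (key-step precursor; epimers at C5 and C9) | ClC(=O)C1C(C)(C)CC=C[C@@]1(C)C(CC[C@H](C)CCOC(C)=O)C(C)=C | intermediate
21 | 15-acetoxy-8-chlorolabd-1-en-6-one (C10 and C13 as in 22; isomers at C5, C8, C9) | CC(=O)OCC[C@@H](C)CCC1C(C)(Cl)CC(=O)C2C(C)(C)CC=C[C@@]12C | intermediate (not isolated)
22 | (5R,9R,10S,13S)-15-acetoxylabda-1,7-dien-6-one (trans-fused; H-5 and H-9 anti to C20) | CC(=O)OCC[C@@H](C)CC[C@@H]1C(C)=CC(=O)[C@@H]2C(C)(C)CC=C[C@@]12C | intermediate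
23 | (5R,9R,10S,13S)-15-acetoxylabda-1,7-dien-6-ol (C6 epimers) | CC(=O)OCC[C@@H](C)CC[C@@H]1C(C)=CC(O)[C@@H]2C(C)(C)CC=C[C@@]12C | intermediate
24 | (5R,9R,10R,13S)-15-acetoxylabda-1,7-diene | CC(=O)OCC[C@@H](C)CC[C@@H]1C(C)=CC[C@@H]2C(C)(C)CC=C[C@@]12C | intermediate
25 | B-[15-acetoxylabd-7-en-2-yl]-9-borabicyclo[3.3.1]nonane (boron on C2, on the face opposite C20) | CC(=O)OCC[C@@H](C)CC[C@@H]1C(C)=CC[C@@H]2C(C)(C)C[C@@H](B3C4CCCC3CCC4)C[C@@]12C | intermediate (not isolated)
26 | (2R,5R,9R,10R,13S)-labd-7-ene-2,15-diol | OCC[C@@H](C)CC[C@@H]1C(C)=CC[C@@H]2C(C)(C)C[C@@H](O)C[C@@]12C | intermediate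
27 | (2R,5R,9R,10R,13S)-labd-7-ene-2,15-diyl diacetate (CNP0220683.1) | CC(=O)OCC[C@@H](C)CC[C@@H]1C(C)=CC[C@@H]2C(C)(C)C[C@@H](OC(C)=O)C[C@@]12C | target

**Step count**

Total: 16 steps. Longest linear sequence: 13 steps (steps 1–3, then 7–16; the chain branch, steps 4–6 then 7–16, is equally long).

**Steps most likely to fail**

Step 12. The ring closure itself is expected to be robust; the weak point is that the drain of the minor isomers may stall. The cis-fused ketone has to give up a shielded H-5, the 9-epimer an equatorial H-9 that is poorly aligned with the enone π-system, and allylic strain between C17 and an equatorial C11 may flatten the C9 equilibrium. The fallback replaces thermodynamic selection at C9 by kinetic protonation. It sets out from 22 as the isomer mixture. KOtBu in t-BuOH/THF at room temperature should convert it into the potassium C6–C9 dienolate, with C5 equilibrating in the same medium. Inverse quench into cold aqueous AcOH should protonate C7 and give the deconjugated 15-acetoxylabda-1,8-dien-6-one F1, in which C9 is no longer a stereocentre. Brief treatment with catalytic DBU in CH2Cl2 at room temperature should then move the alkene back into conjugation, the proton entering C9 axially and anti to C20, and the sequence comes back to the route at 22.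

Step 8. The [3,3] shift has to build a quaternary carbon next to C5 from an α-substituted, weakly enolised acetoacetate, and at 180 °C ionisation or elimination of the allylic ester to a cyclohexadiene may outrun it. The fallback runs the rearrangement in the Ireland–Claisen manifold near room temperature. It sets out from 15, which TMSOTf and Et3N in CH2Cl2 at 0 °C should convert by soft enolisation into the bis(trimethylsilyl) dienol ether F2, an O-allyl O-silyl ketene acetal. This should rearrange at 25–60 °C in toluene with the same suprafacial transfer from C2 to C10. Dilute HCl in THF then removes the silyl groups to give 16, which loses CO2 and comes back to the route at 17.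

Step 14. Hydride may be captured at C8 instead of C6, or the allyl cation may lose a proton and give ring B dienes. The fallback removes the C6 oxygen through the allyl radical instead of the cation (Barton–McCombie deoxygenation). It sets out from 23, which NaH, CS2 and MeI in THF should convert into the S-methyl xanthate F3; should this rearrange to the C8 dithiocarbonate, the same radical results. Bu3SnH and AIBN in toluene at 90 °C should generate the C6–C7–C8 allyl radical, which cannot eliminate and should take hydrogen at the less hindered C6 terminus, coming back to the route at 24.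

**Further compounds**

F1 | step 12 | 15-acetoxylabda-1,8-dien-6-one (C5, C10 and C13 as in 22) | CC(=O)OCC[C@@H](C)CCC1=C(C)CC(=O)[C@@H]2C(C)(C)CC=C[C@@]12C
F2 | step 8 | allyl (4R)-4-{[(5S)-7-acetoxy-5-methyl-1-(trimethylsilyloxy)-2-[1-(trimethylsilyloxy)ethenyl]hept-1-en-1-yl]oxy}-2,6,6-trimethylcyclohex-2-ene-1-carboxylate | C=CCOC(=O)C1C(C)=C[C@H](OC(O[Si](C)(C)C)=C(CC[C@H](C)CCOC(C)=O)C(=C)O[Si](C)(C)C)CC1(C)C
F3 | step 14 | O-[15-acetoxylabda-1,7-dien-6-yl] S-methyl dithiocarbonate (C5, C9, C10 and C13 as in 23) | CC(=O)OCC[C@@H](C)CC[C@@H]1C(C)=CC(OC(=S)SC)[C@@H]2C(C)(C)CC=C[C@@]12C
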